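The easy step comes first: in the blue run the left-handed substrate reads 0% at 2.00 min, so I book it as one equivalent of partner used at the start.

| setting | blue | violet | flask |
|---|---|---|---|
| left-handed substrate | 10 mM | 10 mM | 10 mM |
| right-handed substrate | 10 mM | 10 mM | 10 mM |
| partner | 4.2 equiv | 6.6 equiv | 3.00 equiv |
| protic impurity | 0.20 mM | 0.20 mM | 0.200 mM |
| catalyst | 0.2 mol% | 0.2 mol% | 0.2 mol% |
| added ligand | 14 µM | 14 µM | 14 µM |
| remark | run made earlier | run made earlier |  |
| time |  |  | 12 min |

| run | time / min | left-handed substrate / % | right-handed substrate / % | left-handed product / % |
|---|---|---|---|---|
| blue | 2.00 | 0 | 32 | 48 |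
| blue | 4.00 | 1 | 21 | 51 |
| blue | 5.00 | 0 | 23 | 52 |
| blue | 8.00 | 0 | 12 | 49 |
| violet | 2.00 | 2 | 23 | 48 |
| violet | 4.00 | 1 | 13 | 50 |
| violet | 5.00 | 0 | 7 | 50 |
| violet | 8.00 | 0 | 5 | 46 |

(scatter of a reading: 2 percentage points)

* part of the left-handed substrate and right-handed substrate charged together that has reacted at 12 min
* excess of left-handed product over right-handed product in the product at 12 min
* excess of right-handed substrate over left-handed substrate among what is left of the two at 12 min

- catalyst is single-handed; left-handed substrate and right-handed substrate are mirror images of each other, charged as a racemate, each of them at the stated concentration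
- an excess is the difference of the two amounts in percent of their sum
- an excess is below zero if the other one leads

The right-handed substrate will take a second equivalent and the protic impurity 0.0200, so I set the surplus of partner at its charge minus two. With the catalyst loading held, I take the rate as first order in partner and in right-handed substrate. On that booking the ratio of partner to right-handed substrate starts at the surplus plus one and doubles every h divided by the surplus.

The blue run has a surplus of 2.20 and its last reading puts 24.0% of its right-handed charge still there at 8.00 min. That gives 10.6 min for h, the pseudo-first-order half-life of right-handed substrate at one equivalent of partner. The last reading of the violet run, 5% with a scatter of 2 percentage points, gives 12.0 min, and I carry the blue value.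

My reckoning rests on two times, h and 12 min. The flask has a surplus of 1.00, so its ratio starts at 2.00 and makes 1.14 doublings, reaching 4.40. I reckon 14.7% of the total charge left as right-handed substrate, which means c of 85.3% and eP of 17.2%.

The forecast, which differs from my c and eP, says c of 86%, eP of 16% and eS of 100%, noting that “The apparent k sags slightly with time”.

The flask gives c of 85.4%, eP of 17.1% and eS of >99.9%.

    partner + catalyst + left-handed substrate → catalyst + left-handed product (k = 69000 M⁻² s⁻¹)
    partner + catalyst + right-handed substrate → catalyst + right-handed product (k = 6400 M⁻² s⁻¹)
    partner + protic impurity → quenched reagent (k = 25.0 M⁻¹ s⁻¹)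
    catalyst + added ligand ⇌ idle complex, settled at all times (K = 16000 M⁻¹)
    partner → decomposition product (k = 6.10 × 10⁻⁶ s⁻¹)

In the flask the half-life of left-handed substrate by its own step, 0.41 min at 0.371 min, is short against 12 min, while 29% of the right-handed charge stands at 12.0 min, a ratio of partner to right-handed substrate of 4.32; the reaction of partner with protic impurity makes no difference to c. For a neighbour flask with 0.8 mol% of catalyst, taking h as a quarter of its value gives 2.64 min, hence 4.55 doublings and 1.09% right-handed substrate; that neighbour computes to 0.944%, with c of 99.1% and eP of 0.953%.

All runs stem from a simulated flask for substances that don't exist, noise included.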